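Remark on the chemistry: 1,1-bis(benzyloxy)ethene (17) is assumed not to be a catalogue compound and is therefore prepared in steps 9 and 10; dibenzyl 3-oxopentanedioate (4) and 1,1-dimethoxyethene (9) are assumed to be purchased. The target has no stereocentres; the bridged intermediates 10 and 18 are racemic and lose their stereocentres on aromatisation.

## Analysis of the target

The target (25) is a depside: two benzene rings joined by a single aryl ester, with no stereocentre. Ring A, the acyl part, carries the ester carbonyl at C1, a free hydroxyl at C2, a methoxy group at C4 and a 2-oxoheptyl chain at C6. Ring B, the phenol part, carries a free carboxyl at C1, a methoxy group at C2, the acylated oxygen at C4 and the same 2-oxoheptyl chain at C6. The two rings therefore share one carbon skeleton and differ only in which ring oxygen is methylated, so three oxygen functions must be told apart on each ring. The aryl ester does not survive saponification, so the ring B carboxyl must be released without hydroxide. Each benzylic ketone sits ortho to a carbonyl group, and its enol can lactonise to an isocoumarin, in ring A with expulsion of ring B; the ketones therefore stay masked until the rings are joined. The structural feature used here is that C6 (side chain), C1 (carboxyl) and C2 (oxygen) of ring A are contiguous and map onto C6, C5 and C4 of a 2-pyrone-5-carboxylate. C3 is then pyrone C3, and C4 with its methoxy group plus C5 come from a two-carbon ketene acetal; ring B has the same triad, so one pyrone scaffold can serve both rings.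

## Retrosynthetic reasoning

**25 to 24.** The last bond cut is the O–benzyl bond of the ring B ester. Hydrogenolysis is neutral and leaves the aryl ester alone, whereas any hydrolytic release of the carboxyl would also cleave the depside. The forward step must touch only the benzyl group of 24.

**24 to 23.** The two ketones are traced back to dioxolanes. Masked, the side chains cannot enolise towards the neighbouring carbonyl groups during ring construction and coupling. Unmasking is placed before the final hydrogenolysis so that the weak-acid step meets an ester, not a free acid, next to the new ring B ketone.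

**23 to 13 and 22.** The aryl ester C–O bond is the only link between the rings, and cutting it gives two fragments of equal size. The forward reaction must acylate the para hydroxyl of 22 with the carboxyl of 13 under non-basic conditions; the hydrogen-bonded ortho hydroxyl of 13 is left free.

**13 to 12.** Both O–benzyl bonds of 12 are cut together. One hydrogenolysis removes the ester and the ether, so no selective ester cleavage at a di-ortho-substituted benzoate is needed.

**12 to 8 and 9 (key disconnection).** Ring A is cut at C3–C4 and C5–C6. This puts all three contiguous substituents (side chain, carboxyl, oxygen) into one fragment, pyrone 8, and leaves the methoxy-bearing carbon in the catalogue ketene acetal 9. No other pair of ring bonds gives a fragment in which the relative positions of three substituents are fixed by a simple heterocycle. The forward reaction must join the CH2 of 9 to pyrone C6 and the acetal carbon to C3, then lose the lactone bridge and one alkoxy group. The C5 ester polarises the diene in this sense.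

**22 to 21, 20, then 14 and 17.** Ring B is cut at the same two bonds. Its pyrone (14) carries the methoxy group, and the para oxygen must arrive in removable form, so the ketene acetal is the dibenzyl compound 17; a methyl ether at that position could not be told apart from the C2 methoxy group. Since an aryl benzyl ether cannot be removed reliably beside a benzyl ester, both are cleaved (20 to 21) and the carboxyl alone is re-benzylated (21 to 22). Acetal 17 is traced to bromoacetal 16 by elimination and to the catalogue acetal 15 by acetal exchange.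

**8 and 14 to 7.** Both pyrones come from one hydroxypyrone 7 by cutting the O–alkyl bond. The choice of alcohol in a neutral O-alkylation decides whether the material becomes ring A or ring B.

**7 to 6, then 3 and 4.** The lactone C–O bond of 7 is cut to the open tricarbonyl compound 6, and the C–C bond between its acyl group and the central carbon is cut to acid 3 and the symmetric keto diester 4. In 6 only one six-membered enol lactone is possible, so the pyrone substitution is unambiguous. An annulation of a β-keto ester with a diacid chloride was considered for this ring but releases strong acid beside the dioxolane; the magnesium-mediated acylation of 4 is neutral to weakly basic.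

**3 to 2 to 1.** Acid 3 comes from ester 2 by saponification, and 2 from the catalogue β-keto ester 1 by ketalisation. The five-carbon tail and the ketone oxidation level of both side chains are thus bought in 1.

## Alternatives that were turned down

**Alternative 1:** Ring B would be cut at C1–carboxyl and C6–CH2 together, leading back to an aryne and dibenzyl malonate (A2).
- Forward key step: fluoride releases the aryne from 4-(allyloxy)-2-methoxy-6-(trimethylsilyl)phenyl triflate (A1). The malonate carbon of A2 adds to the aryne carbon remote from the methoxy group, the resulting aryl anion attacks an ester carbonyl, and the four-membered ring opens to the homophthalate benzyl 4-(allyloxy)-2-[2-(benzyloxy)-2-oxoethyl]-6-methoxybenzoate (A3).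
- For: the conditions are mild, and the regiochemistry follows from the inductive effect of the ortho methoxy group. The C4 oxygen arrives as an allyl ether that a zerovalent palladium catalyst removes beside a benzyl ester. On this point the alternative is stronger, since the chosen route needs steps 11 to 13 to reach the same free phenol.
- Against: A3 carries carboxyl oxidation level on both arms. Converting its CH2–CO2Bn arm into the 2-oxoheptyl ketone means differentiating two benzyl esters and then adding a pentyl unit once at a doubly activated methylene ortho to an ester, where enolisation leads into isocoumarin-type closures. A1 is a multistep compound, the step builds no ring, and ring A would need a second, differently oxygenated silyl triflate.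
- Comparison: the chosen strategy has the masked ketone chain in place from 3 and makes both rings from 7.

**Alternative 2:** Ring A would be cut at the bond between the carboxyl-bearing carbon and the carbon bearing the side chain (chain C2–C7).
- Forward key step: the aryl triketo ester benzyl 2-methoxy-6-[(2-pentyl-1,3-dioxolan-2-yl)methyl]-4-{[3,5,7-trioxo-8-(2-pentyl-1,3-dioxolan-2-yl)octanoyl]oxy}benzoate (A4) undergoes aldol condensation of C2 onto the C7 ketone, dehydration and enolisation. The product is benzyl 4-({2,4-dihydroxy-6-[(2-pentyl-1,3-dioxolan-2-yl)methyl]benzoyl}oxy)-2-methoxy-6-[(2-pentyl-1,3-dioxolan-2-yl)methyl]benzoate (A5).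
- For: ring A and the depside bond come from one open chain, the aromatisation is irreversible, and ring A needs no protecting group. In count of operations on ring A this is shorter than the chosen route.
- Against: in A4 the aryloxy group is the best leaving group in the molecule. Lactonisation of the C5 enol onto C1 (to a 4-hydroxy-2-pyrone) and Claisen closure of C6 onto C1 both expel the phenoxide of 22 and destroy the depside, and steering a triketo aryl ester into the aldol mode is not secured by anything in the substrate. A4 itself requires polyanion chemistry in the presence of an aryl ester. A5 still needs selective methylation at O4, and ring B (22) must still be made by another method.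
- Comparison: the chosen strategy forms the aryl ester only after both rings are complete and never exposes it to enolate chemistry.

**Alternative 3:** Ring B would be cut at C1–C2 and C5–C6.
- Forward key step: 1,1-dimethoxy-3-(trimethylsilyloxy)buta-1,3-diene (A6) adds to benzyl 4-(2-pentyl-1,3-dioxolan-2-yl)but-2-ynoate (A7). The nucleophilic CH2 terminus of A6 bonds to the β-carbon of A7; loss of one methoxy group as the alcohol and desilylation give benzyl 4-hydroxy-2-methoxy-6-[(2-pentyl-1,3-dioxolan-2-yl)methyl]benzoate (A8), which is identical with 22.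
- For: A8 is reached in one step with the methoxy and hydroxyl groups already differentiated, and no carbon is lost. For ring B this is clearly stronger than steps 8 to 13 of the chosen route.
- Against: A7 has a methylene flanked by an ynoate and a ketal, so base or heat can isomerise it to an allenoate or open the dioxolane by β-elimination. The disubstituted, β-branched alkyne is a slow dienophile at temperatures that A6 tolerates. Ring A has the opposite oxygen pattern and would need a second diene.
- Comparison: the chosen strategy offers a single stock intermediate (7) for both rings and fragments (8, 14) that are stable, crystalline-type heteroaromatics. It pays for this with the three-step detour to the free phenol of ring B.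

Key step: step 6

## Route

Step 1
Reactants: 1 ethyl 3-oxooctanoate
Product: 2 ethyl 2-(2-pentyl-1,3-dioxolan-2-yl)acetate
Conditions: HOCH2CH2OH (3 equiv), TsOH·H2O (cat.), PhMe, reflux, Dean–Stark
Reagents that add atoms: ethylene glycol, OCCO
Why: Acid-catalysed ketalisation with azeotropic removal of water; the ketone of the β-keto ester reacts and the ester is inert, and masking the ketone now blocks every later cyclisation of the side chain.

Step 2
Reactants: 2 ethyl 2-(2-pentyl-1,3-dioxolan-2-yl)acetate
Product: 3 2-(2-pentyl-1,3-dioxolan-2-yl)acetic acid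
Conditions: LiOH, THF/MeOH/H2O, rt; then cold 1 M HCl to pH 3–4, immediate extraction
Reagents that add atoms: lithium hydroxide, [Li+].[OH-]
Why: Saponification of an unhindered ethyl ester; the dioxolane is stable to base, and brief cold acidification releases the acid without ketal hydrolysis or decarboxylation.

Step 3
Reactants: 3 2-(2-pentyl-1,3-dioxolan-2-yl)acetic acid; 4 dibenzyl 3-oxopentanedioate
Product: 6 dibenzyl 2-[2-(2-pentyl-1,3-dioxolan-2-yl)acetyl]-3-oxopentanedioate, via acyl imidazolide 5 (not isolated)
Conditions: CDI, THF, rt; then 4, MgCl2, Et3N, MeCN, 0 °C → rt; cold aq. citric acid work-up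
Reagents that add atoms: none
Why: The acid is activated as imidazolide 5 under neutral conditions and C-acylates the magnesium chelate of 4 (magnesium-mediated C-acylation of an active methylene compound); chelation directs acylation to carbon, and the product stays as its magnesium enolate, which protects it from a second acylation.

Step 4
Reactants: 6 dibenzyl 2-[2-(2-pentyl-1,3-dioxolan-2-yl)acetyl]-3-oxopentanedioate
Product: 7 benzyl 4-hydroxy-2-oxo-6-[(2-pentyl-1,3-dioxolan-2-yl)methyl]-2H-pyran-5-carboxylate
Conditions: DBU, PhMe, 60 °C; cold aq. citric acid work-up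
Reagents that add atoms: none
Why: Enol lactonisation of a 3,5-dioxo ester to a 4-hydroxy-2-pyrone, the cyclisation mode of triketide esters; the enol oxygen of the side-chain ketone can reach only the terminal benzyl ester through a six-membered ring, so a single pyrone with the ester at C5 and the side chain at C6 should form.

Step 5
Reactants: 7 benzyl 4-hydroxy-2-oxo-6-[(2-pentyl-1,3-dioxolan-2-yl)methyl]-2H-pyran-5-carboxylate
Product: 8 benzyl 4-(benzyloxy)-2-oxo-6-[(2-pentyl-1,3-dioxolan-2-yl)methyl]-2H-pyran-5-carboxylate
Conditions: BnOH, PPh3, DIAD, THF, 0 °C → rt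
Reagents that add atoms: benzyl alcohol, OCc1ccccc1
Why: Mitsunobu O-alkylation of the acidic 4-hydroxy-2-pyrone; the neutral conditions favour alkylation at O4 over C3 and leave the ketal and the acidic C6 methylene untouched.

Step 6
Reactants: 8 benzyl 4-(benzyloxy)-2-oxo-6-[(2-pentyl-1,3-dioxolan-2-yl)methyl]-2H-pyran-5-carboxylate; 9 1,1-dimethoxyethene
Product: 12 benzyl 2-(benzyloxy)-4-methoxy-6-[(2-pentyl-1,3-dioxolan-2-yl)methyl]benzoate, via bridged lactone cycloadduct 10 (not isolated), via cyclohexadiene acetal 11 (not isolated)
Conditions: 9 (5 equiv), K2CO3 (trace), PhMe, sealed tube, 110 °C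
Reagents that add atoms: none
Why: This is an inverse-electron-demand Diels–Alder reaction of a 2-pyrone-5-carboxylate with a ketene acetal, the reaction type by which coumalate esters are converted into 4-alkoxybenzoates. The CH2 terminus of 9 bonds to pyrone C6, which is β to the C5 ester and vinylogous to the lactone carbonyl, and the acetal carbon bonds to C3. The two bonds form in a concerted but strongly asynchronous (4+2) process, or stepwise through a zwitterion that closes by 6-(enolexo)-exo-trig attack of C3 on the oxocarbenium carbon; either way the six-membered carbocycle is closed as bridged lactone 10. Cycloreversion of 10 expels CO2 to give diene 11, and 1,2-elimination of methanol, driven by aromatisation, gives 12. The bridgehead stereocentres of 10 form as a racemate and are destroyed again, so no stereocontrol is needed. The one selectivity required is regiochemical: the C5 ester makes C6 the electrophilic terminus, so the methoxy-bearing carbon ends para to the carboxyl and the side chain stays ortho to it. The 4-benzyloxy donor only lowers the rate, which is met by excess 9, heat and exclusion of acid (trace K2CO3) so that 9 does not polymerise; benzyl ester, benzyl ether and dioxolane are inert under these neutral conditions.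

Step 7
Reactants: 12 benzyl 2-(benzyloxy)-4-methoxy-6-[(2-pentyl-1,3-dioxolan-2-yl)methyl]benzoate
Product: 13 2-hydroxy-4-methoxy-6-[(2-pentyl-1,3-dioxolan-2-yl)methyl]benzoic acid
Conditions: H2 (1 atm), 10% Pd/C, EtOAc, rt
Reagents that add atoms: none
Why: Hydrogenolysis over Pd/C cleaves the benzyl ester and the aryl benzyl ether in one operation; arene, methyl ether and dioxolane are untouched in a neutral aprotic solvent, and the acid is used promptly.

Step 8
Reactants: 7 benzyl 4-hydroxy-2-oxo-6-[(2-pentyl-1,3-dioxolan-2-yl)methyl]-2H-pyran-5-carboxylate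
Product: 14 benzyl 4-methoxy-2-oxo-6-[(2-pentyl-1,3-dioxolan-2-yl)methyl]-2H-pyran-5-carboxylate
Conditions: MeOH, PPh3, DIAD, THF, 0 °C → rt
Reagents that add atoms: methanol, CO
Why: Mitsunobu O-methylation of the same hydroxypyrone under the neutral conditions of step 5; it fixes the future C2 methoxy group of ring B.

Step 9
Reactants: 15 2-bromo-1,1-diethoxyethane
Product: 16 2-bromo-1,1-bis(benzyloxy)ethane
Conditions: BnOH (2.2 equiv), TsOH·H2O (cat.), 100 °C, EtOH distilled off
Reagents that add atoms: benzyl alcohol, OCc1ccccc1
Why: Acid-catalysed acetal exchange driven by distilling off the lower-boiling ethanol; the primary bromide is inert.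

Step 10
Reactants: 16 2-bromo-1,1-bis(benzyloxy)ethane
Product: 17 1,1-bis(benzyloxy)ethene
Conditions: KOtBu, THF, 0 °C → rt
Reagents that add atoms: none
Why: E2 dehydrobromination of a bromoacetal by a hindered alkoxide, the classical preparation of ketene acetals; the bulky base and the β-branched bromide suppress substitution.

Step 11
Reactants: 14 benzyl 4-methoxy-2-oxo-6-[(2-pentyl-1,3-dioxolan-2-yl)methyl]-2H-pyran-5-carboxylate; 17 1,1-bis(benzyloxy)ethene
Product: 20 benzyl 4-(benzyloxy)-2-methoxy-6-[(2-pentyl-1,3-dioxolan-2-yl)methyl]benzoate, via bridged lactone cycloadduct 18 (not isolated), via cyclohexadiene acetal 19 (not isolated)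
Conditions: 17 (3 equiv), K2CO3 (trace), PhMe, sealed tube, 100 °C
Reagents that add atoms: none
Why: The same inverse-demand Diels–Alder, cycloreversion and elimination sequence as step 6, with the regiochemistry again set by the C5 ester; the ketene acetal delivers the para oxygen as a benzyl ether, and the temperature is held at 100 °C because benzyl ketene acetals can rearrange by 1,3-benzyl shift.

Step 12
Reactants: 20 benzyl 4-(benzyloxy)-2-methoxy-6-[(2-pentyl-1,3-dioxolan-2-yl)methyl]benzoate
Product: 21 4-hydroxy-2-methoxy-6-[(2-pentyl-1,3-dioxolan-2-yl)methyl]benzoic acid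
Conditions: H2 (1 atm), 10% Pd/C, EtOAc, rt
Reagents that add atoms: none
Why: Hydrogenolysis of both benzyl groups over Pd/C; loss of the ester together with the ether is accepted, since no reliable method removes an aryl benzyl ether beside a benzyl ester.

Step 13
Reactants: 21 4-hydroxy-2-methoxy-6-[(2-pentyl-1,3-dioxolan-2-yl)methyl]benzoic acid
Product: 22 benzyl 4-hydroxy-2-methoxy-6-[(2-pentyl-1,3-dioxolan-2-yl)methyl]benzoate
Conditions: BnBr, KHCO3, DMF, rt
Reagents that add atoms: benzyl bromide, BrCc1ccccc1
Why: Chemoselective carboxylate alkylation: KHCO3 deprotonates the carboxylic acid but not the phenol, and the carboxylate is benzylated by SN2 at an oxygen remote from the two ortho substituents.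

Step 14
Reactants: 13 2-hydroxy-4-methoxy-6-[(2-pentyl-1,3-dioxolan-2-yl)methyl]benzoic acid; 22 benzyl 4-hydroxy-2-methoxy-6-[(2-pentyl-1,3-dioxolan-2-yl)methyl]benzoate
Product: 23 benzyl 4-({2-hydroxy-4-methoxy-6-[(2-pentyl-1,3-dioxolan-2-yl)methyl]benzoyl}oxy)-2-methoxy-6-[(2-pentyl-1,3-dioxolan-2-yl)methyl]benzoate
Conditions: DCC, PhMe, 0 °C → rt
Reagents that add atoms: none
Why: Carbodiimide esterification of a salicylic acid with a phenol, the standard depside coupling; the 2-hydroxyl of 13 is hydrogen-bonded to its carboxyl and hindered, so the free para phenol of 22 is the acyl acceptor, and a non-polar solvent without base limits N-acylurea formation.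

Step 15
Reactants: 23 benzyl 4-({2-hydroxy-4-methoxy-6-[(2-pentyl-1,3-dioxolan-2-yl)methyl]benzoyl}oxy)-2-methoxy-6-[(2-pentyl-1,3-dioxolan-2-yl)methyl]benzoate
Product: 24 benzyl 4-{[2-hydroxy-4-methoxy-6-(2-oxoheptyl)benzoyl]oxy}-2-methoxy-6-(2-oxoheptyl)benzoate
Conditions: PPTS, acetone/H2O (9:1), 50 °C
Reagents that add atoms: water, O
Why: Mild acid-catalysed hydrolysis of both dioxolanes; it is run at the benzyl ester stage so that no free carboxylic acid sits next to the new ring B ketone, and weak acid at moderate temperature is chosen because enol lactonisation of the ring A ketone onto the depside carbonyl is the known degradation path of such compounds.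

Step 16
Reactants: 24 benzyl 4-{[2-hydroxy-4-methoxy-6-(2-oxoheptyl)benzoyl]oxy}-2-methoxy-6-(2-oxoheptyl)benzoate
Product: 25 4-{[2-hydroxy-4-methoxy-6-(2-oxoheptyl)benzoyl]oxy}-2-methoxy-6-(2-oxoheptyl)benzoic acid
Conditions: H2 (1 atm), 10% Pd/C, EtOAc, rt
Reagents that add atoms: none
Why: Neutral hydrogenolysis of the benzyl ester as the last step; the aryl ester, the non-conjugated ketones and the phenol are inert and toluene is the only by-product, so the acid needs no aqueous treatment.

## Compound list

1 | ethyl 3-oxooctanoate | CCCCCC(=O)CC(=O)OCC | starting material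
2 | ethyl 2-(2-pentyl-1,3-dioxolan-2-yl)acetate | CCCCCC1(CC(=O)OCC)OCCO1 | intermediate
3 | 2-(2-pentyl-1,3-dioxolan-2-yl)acetic acid | CCCCCC1(CC(=O)O)OCCO1 | intermediate
4 | dibenzyl 3-oxopentanedioate | O=C(CC(=O)OCc1ccccc1)CC(=O)OCc1ccccc1 | starting material
5 | 1-(1H-imidazol-1-yl)-2-(2-pentyl-1,3-dioxolan-2-yl)ethan-1-one | CCCCCC1(CC(=O)n2ccnc2)OCCO1 | intermediate (not isolated)
6 | dibenzyl 2-[2-(2-pentyl-1,3-dioxolan-2-yl)acetyl]-3-oxopentanedioate | CCCCCC1(CC(=O)C(C(=O)OCc2ccccc2)C(=O)CC(=O)OCc2ccccc2)OCCO1 | intermediate
7 | benzyl 4-hydroxy-2-oxo-6-[(2-pentyl-1,3-dioxolan-2-yl)methyl]-2H-pyran-5-carboxylate | O=c1cc(O)c(C(=O)OCc2ccccc2)c(CC2(CCCCC)OCCO2)o1 | intermediate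
8 | benzyl 4-(benzyloxy)-2-oxo-6-[(2-pentyl-1,3-dioxolan-2-yl)methyl]-2H-pyran-5-carboxylate | O=c1cc(OCc2ccccc2)c(C(=O)OCc2ccccc2)c(CC2(CCCCC)OCCO2)o1 | intermediate
9 | 1,1-dimethoxyethene | C=C(OC)OC | starting material
10 | benzyl 5-(benzyloxy)-8,8-dimethoxy-3-oxo-1-[(2-pentyl-1,3-dioxolan-2-yl)methyl]-2-oxabicyclo[2.2.2]oct-5-ene-6-carboxylate (racemic) | O=C1OC2(CC3(CCCCC)OCCO3)CC(OC)(OC)C1C(OCc1ccccc1)=C2C(=O)OCc1ccccc1 | intermediate (not isolated)
11 | benzyl 6-(benzyloxy)-4,4-dimethoxy-2-[(2-pentyl-1,3-dioxolan-2-yl)methyl]cyclohexa-1,5-diene-1-carboxylate | COC1(OC)CC(CC2(CCCCC)OCCO2)=C(C(=O)OCc2ccccc2)C(OCc2ccccc2)=C1 | intermediate (not isolated)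
12 | benzyl 2-(benzyloxy)-4-methoxy-6-[(2-pentyl-1,3-dioxolan-2-yl)methyl]benzoate | CCCCCC1(Cc2cc(OC)cc(OCc3ccccc3)c2C(=O)OCc2ccccc2)OCCO1 | intermediate
13 | 2-hydroxy-4-methoxy-6-[(2-pentyl-1,3-dioxolan-2-yl)methyl]benzoic acid | CCCCCC1(Cc2cc(OC)cc(O)c2C(=O)O)OCCO1 | intermediate
14 | benzyl 4-methoxy-2-oxo-6-[(2-pentyl-1,3-dioxolan-2-yl)methyl]-2H-pyran-5-carboxylate | COc1cc(=O)oc(CC2(CCCCC)OCCO2)c1C(=O)OCc1ccccc1 | intermediate
15 | 2-bromo-1,1-diethoxyethane | CCOC(CBr)OCC | starting material
16 | 2-bromo-1,1-bis(benzyloxy)ethane | BrCC(OCc1ccccc1)OCc1ccccc1 | intermediate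
17 | 1,1-bis(benzyloxy)ethene | C=C(OCc1ccccc1)OCc1ccccc1 | intermediate
18 | benzyl 8,8-bis(benzyloxy)-5-methoxy-3-oxo-1-[(2-pentyl-1,3-dioxolan-2-yl)methyl]-2-oxabicyclo[2.2.2]oct-5-ene-6-carboxylate (racemic) | O=C1OC2(CC3(CCCCC)OCCO3)CC(OCc3ccccc3)(OCc3ccccc3)C1C(OC)=C2C(=O)OCc1ccccc1 | intermediate (not isolated)
19 | benzyl 4,4-bis(benzyloxy)-6-methoxy-2-[(2-pentyl-1,3-dioxolan-2-yl)methyl]cyclohexa-1,5-diene-1-carboxylate | COC1=CC(OCc2ccccc2)(OCc2ccccc2)CC(CC2(CCCCC)OCCO2)=C1C(=O)OCc1ccccc1 | intermediate (not isolated)
20 | benzyl 4-(benzyloxy)-2-methoxy-6-[(2-pentyl-1,3-dioxolan-2-yl)methyl]benzoate | CCCCCC1(Cc2cc(OCc3ccccc3)cc(OC)c2C(=O)OCc2ccccc2)OCCO1 | intermediate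
21 | 4-hydroxy-2-methoxy-6-[(2-pentyl-1,3-dioxolan-2-yl)methyl]benzoic acid | CCCCCC1(Cc2cc(O)cc(OC)c2C(=O)O)OCCO1 | intermediate
22 | benzyl 4-hydroxy-2-methoxy-6-[(2-pentyl-1,3-dioxolan-2-yl)methyl]benzoate | CCCCCC1(Cc2cc(O)cc(OC)c2C(=O)OCc2ccccc2)OCCO1 | intermediate
23 | benzyl 4-({2-hydroxy-4-methoxy-6-[(2-pentyl-1,3-dioxolan-2-yl)methyl]benzoyl}oxy)-2-methoxy-6-[(2-pentyl-1,3-dioxolan-2-yl)methyl]benzoate | CCCCCC1(Cc2cc(OC)cc(O)c2C(=O)Oc2cc(CC3(CCCCC)OCCO3)c(C(=O)OCc3ccccc3)c(OC)c2)OCCO1 | intermediate
24 | benzyl 4-{[2-hydroxy-4-methoxy-6-(2-oxoheptyl)benzoyl]oxy}-2-methoxy-6-(2-oxoheptyl)benzoate | CCCCCC(=O)Cc1cc(OC)cc(O)c1C(=O)Oc1cc(CC(=O)CCCCC)c(C(=O)OCc2ccccc2)c(OC)c1 | intermediate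
25 | 4-{[2-hydroxy-4-methoxy-6-(2-oxoheptyl)benzoyl]oxy}-2-methoxy-6-(2-oxoheptyl)benzoic acid | CCCCCC(=O)Cc1cc(OC)cc(O)c1C(=O)Oc1cc(CC(=O)CCCCC)c(C(=O)O)c(OC)c1 | target

## Step count and risk

Total step count: 16. Longest linear sequence: 11 steps (steps 1, 2, 3, 4, 8, 11, 12, 13, 14, 15, 16). The ring A branch (steps 5, 6, 7) and the reagent branch (steps 9, 10) are shorter.

Steps least certain to work:

**Step 6 (key step).** The most likely failure is a cycloaddition that is too slow. The 4-benzyloxy group donates into the diene, and C6 carries a β-branched substituent, so polymerisation of 9, or its consumption by the methanol that is released, could outrun bond formation at C6. A second risk is that a zwitterion, once formed, opens the pyrone ring instead of closing onto C3.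
- Fallback, setting out from 7 and returning at 13: the 4-hydroxyl of 7 is sulfonylated (TsCl, Et3N, CH2Cl2, 0 °C) to benzyl 2-oxo-6-[(2-pentyl-1,3-dioxolan-2-yl)methyl]-4-(tosyloxy)-2H-pyran-5-carboxylate F1, in which the C4 oxygen no longer feeds electron density into the diene.
- This electron-poorer pyrone should react with 9 at lower temperature and with the same ester-controlled regiochemistry to give benzyl 4-methoxy-6-[(2-pentyl-1,3-dioxolan-2-yl)methyl]-2-(tosyloxy)benzoate F2.
- Hydrogenolysis (H2, Pd/C) then gives 4-methoxy-6-[(2-pentyl-1,3-dioxolan-2-yl)methyl]-2-(tosyloxy)benzoic acid F3. Cleavage of the aryl sulfonate with aqueous KOH in dioxane at 60 °C, followed by cold acidification, returns 13.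
- The approach changes from thermal forcing of a donor-substituted diene to electronic activation of the diene, with the sulfonate serving as phenol protection.

**Step 11.** The dienophile 17 may be lost by thermal 1,3-benzyl migration to an ester before it has reacted, and its two benzyloxy groups add steric hindrance at the bond-forming acetal carbon.
- Fallback, setting out from 14 and returning at 22: 14 is heated with purchasable 1-(tert-butyldimethylsilyloxy)-1-methoxyethene in toluene. After loss of CO2, the mixed silyl methyl acetal should aromatise with loss of methanol to benzyl 4-[(tert-butyldimethylsilyl)oxy]-2-methoxy-6-[(2-pentyl-1,3-dioxolan-2-yl)methyl]benzoate F4, and buffered fluoride (TBAF, AcOH, THF) would give 22 directly.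
- This bypasses 20 and 21 and makes steps 9, 10, 12 and 13 unnecessary.
- It is not the main route because a silyl ketene acetal can divert into a Mukaiyama–Michael addition with silyl transfer, and because the direction of the final elimination is less certain than with a symmetric dialkyl acetal.

**Step 3.** The acylation may stop short because an acyl imidazolide is a modest electrophile and the chelated enolate of 4 a modest nucleophile. O-acylation, or a second acylation at the other methylene of 4, could compete.
- Fallback, setting out from 3 and returning at 7: imidazolide 5 is condensed with the magnesium salt of monobenzyl malonate (MgCl2, Et3N, THF), with loss of CO2, to give benzyl 3-oxo-4-(2-pentyl-1,3-dioxolan-2-yl)butanoate F5.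
- The magnesium enolate of F5 (MgCl2, pyridine, CH2Cl2) is C-acylated with methyl 3-chloro-3-oxopropanoate to give 1-benzyl 5-methyl 2-[2-(2-pentyl-1,3-dioxolan-2-yl)acetyl]-3-oxopentanedioate F6.
- DBU in toluene lactonises F6 with loss of methanol to give 7.
- The roles are reversed: the ketal-bearing component is now the nucleophile, and the electrophile is a simple, reactive acid chloride whose acid is taken up by pyridine.

**Step 14.** The activated salicylic acid may acylate the hydroxyl of a second molecule of 13 or rearrange to the N-acylurea, because the phenol of 22, para to an ester, is a slow acyl acceptor.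
- Fallback, setting out from 12 and returning at 25: the benzyl ester of 12 alone is hydrogenolysed over Pd/C in the presence of pyridine, which suppresses cleavage of aryl benzyl ethers, to give 2-(benzyloxy)-4-methoxy-6-[(2-pentyl-1,3-dioxolan-2-yl)methyl]benzoic acid F7.
- With no free hydroxyl, F7 is coupled with 22 under forcing conditions (EDC·HCl, DMAP, CH2Cl2) to give benzyl 4-({2-(benzyloxy)-4-methoxy-6-[(2-pentyl-1,3-dioxolan-2-yl)methyl]benzoyl}oxy)-2-methoxy-6-[(2-pentyl-1,3-dioxolan-2-yl)methyl]benzoate F8.
- Deketalisation (PPTS, wet acetone) gives benzyl 4-{[2-(benzyloxy)-4-methoxy-6-(2-oxoheptyl)benzoyl]oxy}-2-methoxy-6-(2-oxoheptyl)benzoate F9, and one hydrogenolysis removes both benzyl groups to give 25.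

**Step 15.** Under acid, the freed ring A ketone may enol-lactonise onto the hydrogen-bond-activated depside carbonyl with expulsion of ring B. Alternatively the second dioxolane may hydrolyse only slowly, so that prolonged exposure is needed.
- Fallback, setting out from 23 and returning at 25: the order of the last two steps is reversed. Hydrogenolysis of 23 gives 4-({2-hydroxy-4-methoxy-6-[(2-pentyl-1,3-dioxolan-2-yl)methyl]benzoyl}oxy)-2-methoxy-6-[(2-pentyl-1,3-dioxolan-2-yl)methyl]benzoic acid F10.
- The carboxylic acid of F10 then serves as the only acid for ketal exchange in warm wet acetone, without added catalyst, to give 25.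
- If the hydrogen-bonded hydroxyl proves to be the cause, the variant through F8 and F9 described under step 14 unmasks the ketones while that hydroxyl is still benzylated.

## Further compounds

F1 | step 6 | benzyl 2-oxo-6-[(2-pentyl-1,3-dioxolan-2-yl)methyl]-4-(tosyloxy)-2H-pyran-5-carboxylate | Cc1ccc(cc1)S(=O)(=O)Oc1cc(=O)oc(CC2(CCCCC)OCCO2)c1C(=O)OCc1ccccc1
F2 | step 6 | benzyl 4-methoxy-6-[(2-pentyl-1,3-dioxolan-2-yl)methyl]-2-(tosyloxy)benzoate | CCCCCC1(Cc2cc(OC)cc(OS(=O)(=O)c3ccc(C)cc3)c2C(=O)OCc2ccccc2)OCCO1
F3 | step 6 | 4-methoxy-6-[(2-pentyl-1,3-dioxolan-2-yl)methyl]-2-(tosyloxy)benzoic acid | CCCCCC1(Cc2cc(OC)cc(OS(=O)(=O)c3ccc(C)cc3)c2C(=O)O)OCCO1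
F4 | step 11 | benzyl 4-[(tert-butyldimethylsilyl)oxy]-2-methoxy-6-[(2-pentyl-1,3-dioxolan-2-yl)methyl]benzoate | CCCCCC1(Cc2cc(O[Si](C)(C)C(C)(C)C)cc(OC)c2C(=O)OCc2ccccc2)OCCO1
F5 | step 3 | benzyl 3-oxo-4-(2-pentyl-1,3-dioxolan-2-yl)butanoate | CCCCCC1(CC(=O)CC(=O)OCc2ccccc2)OCCO1
F6 | step 3 | 1-benzyl 5-methyl 2-[2-(2-pentyl-1,3-dioxolan-2-yl)acetyl]-3-oxopentanedioate | CCCCCC1(CC(=O)C(C(=O)OCc2ccccc2)C(=O)CC(=O)OC)OCCO1
F7 | step 14 | 2-(benzyloxy)-4-methoxy-6-[(2-pentyl-1,3-dioxolan-2-yl)methyl]benzoic acid | CCCCCC1(Cc2cc(OC)cc(OCc3ccccc3)c2C(=O)O)OCCO1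
F8 | step 14 | benzyl 4-({2-(benzyloxy)-4-methoxy-6-[(2-pentyl-1,3-dioxolan-2-yl)methyl]benzoyl}oxy)-2-methoxy-6-[(2-pentyl-1,3-dioxolan-2-yl)methyl]benzoate | CCCCCC1(Cc2cc(OC)cc(OCc3ccccc3)c2C(=O)Oc2cc(CC3(CCCCC)OCCO3)c(C(=O)OCc3ccccc3)c(OC)c2)OCCO1
F9 | step 14 | benzyl 4-{[2-(benzyloxy)-4-methoxy-6-(2-oxoheptyl)benzoyl]oxy}-2-methoxy-6-(2-oxoheptyl)benzoate | CCCCCC(=O)Cc1cc(OC)cc(OCc2ccccc2)c1C(=O)Oc1cc(CC(=O)CCCCC)c(C(=O)OCc2ccccc2)c(OC)c1
F10 | step 15 | 4-({2-hydroxy-4-methoxy-6-[(2-pentyl-1,3-dioxolan-2-yl)methyl]benzoyl}oxy)-2-methoxy-6-[(2-pentyl-1,3-dioxolan-2-yl)methyl]benzoic acid | CCCCCC1(Cc2cc(OC)cc(O)c2C(=O)Oc2cc(CC3(CCCCC)OCCO3)c(C(=O)O)c(OC)c2)OCCO1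
A1 | alternative 1 | 4-(allyloxy)-2-methoxy-6-(trimethylsilyl)phenyl trifluoromethanesulfonate | C=CCOc1cc(OC)c(OS(=O)(=O)C(F)(F)F)c([Si](C)(C)C)c1
A2 | alternative 1 | dibenzyl malonate | O=C(CC(=O)OCc1ccccc1)OCc1ccccc1
A3 | alternative 1 | benzyl 4-(allyloxy)-2-[2-(benzyloxy)-2-oxoethyl]-6-methoxybenzoate | C=CCOc1cc(OC)c(C(=O)OCc2ccccc2)c(CC(=O)OCc2ccccc2)c1
A4 | alternative 2 | benzyl 2-methoxy-6-[(2-pentyl-1,3-dioxolan-2-yl)methyl]-4-{[3,5,7-trioxo-8-(2-pentyl-1,3-dioxolan-2-yl)octanoyl]oxy}benzoate | CCCCCC1(CC(=O)CC(=O)CC(=O)CC(=O)Oc2cc(CC3(CCCCC)OCCO3)c(C(=O)OCc3ccccc3)c(OC)c2)OCCO1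
A5 | alternative 2 | benzyl 4-({2,4-dihydroxy-6-[(2-pentyl-1,3-dioxolan-2-yl)methyl]benzoyl}oxy)-2-methoxy-6-[(2-pentyl-1,3-dioxolan-2-yl)methyl]benzoate | CCCCCC1(Cc2cc(O)cc(O)c2C(=O)Oc2cc(CC3(CCCCC)OCCO3)c(C(=O)OCc3ccccc3)c(OC)c2)OCCO1
A6 | alternative 3 | 1,1-dimethoxy-3-(trimethylsilyloxy)buta-1,3-diene | COC(OC)=CC(=C)O[Si](C)(C)C
A7 | alternative 3 | benzyl 4-(2-pentyl-1,3-dioxolan-2-yl)but-2-ynoate | CCCCCC1(CC#CC(=O)OCc2ccccc2)OCCO1
A8 | alternative 3 | benzyl 4-hydroxy-2-methoxy-6-[(2-pentyl-1,3-dioxolan-2-yl)methyl]benzoate | CCCCCC1(Cc2cc(O)cc(OC)c2C(=O)OCc2ccccc2)OCCO1
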